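**Plan**
1. Numbering used throughout: the only ring is a cyclohex-2-en-1-one (C1 = C=O, C2 carries CH2OH, C3 = CH, C4 carries the propionate, C5 the isopropyl group, C6 the side-chain ester). The target is (4S,5S,6R).
2. Retrosynthesis: cut C2–CH2OH (Morita–Baylis–Hillman), replace C4–H by a formyl helper, then cut the ring bonds C3–C4 and C5–C6 together in a [4+2] sense.
3. This leaves a (1E,3Z)-1-amino-3-silyloxy-4-acyloxybutadiene (C3–C2–C1–C6, side-chain ester already on C6) and (Z)-2-(propionyloxy)-4-methylpent-2-enal (C4, C5, isopropyl, propionate).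
4. Enabling feature: the C1=O/C2=C3 enone next to an oxygen-bearing C4 is the retron of an aminosilyloxydiene cycloadduct. Because C4 is a CH–O carbon it can carry CHO during ring formation, which turns the enol ester C4=C5 into a reactive captodative dienophile of the right polarity.
5. Forward: side-chain acid → acyloxymethyl vinylogous amide → diene (steps 1–6); keto acetal → enol propionate → enal (7–9); cycloaddition and unveiling close the ring (10); decarbonylation, hydroxymethylation, desilylation (11–13).
6. Stereochemistry: the chiral hydrogen-bond catalyst selects the enal face (C4 and C5, absolute); the Z-alkene gives cis O/i-Pr at C4/C5; endo approach plus the 3Z enol ether gives trans C5/C6, backed by equilibration α to the ketone; decarbonylation retains C4.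

Key step: step 10

Assumption: the (4R,5R) antipode of the diol catalyst is taken, by analogy with α-substituted acroleins, as the one that leaves the Re face at C2 (Si face at C3) of enal 16 open; both antipodes are commercial and the (4S,5S) one is used if a first run shows the opposite sense.

TBS = tert-butyldimethylsilyl.

**Step 1**
Reactants: 1 (tert-butyldimethylsilyloxy)acetaldehyde; 2 ethyl 2-(triphenylphosphoranylidene)propanoate
Product: 3 ethyl (E)-4-(TBS-oxy)-2-methylbut-2-enoate
Conditions: CH2Cl2, rt → 40 °C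
Reagents that add atoms: none
Why: Wittig olefination with a stabilised α-methyl ylide, which should give the (E)-trisubstituted enoate (ester trans to CH2OTBS) required for the side chain.

**Step 2**
Reactants: 3 ethyl (E)-4-(TBS-oxy)-2-methylbut-2-enoate
Product: 4 (E)-4-(TBS-oxy)-2-methylbut-2-enoic acid
Conditions: LiOH, THF/H2O, rt; then 1 M HCl to pH 4, 0 °C
Reagents that add atoms: lithium hydroxide, [Li+].[OH-]
Why: Ester saponification, under which the primary silyl ether and the alkene geometry should be unaffected (brief cold acidification only).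

**Step 3**
Reactants: 5 (E)-1-methoxy-3-(trimethylsilyloxy)buta-1,3-diene
Product: 6 (E)-1-bromo-4-methoxybut-3-en-2-one
Conditions: N-bromosuccinimide, THF, −78 → 0 °C
Reagents that add atoms: N-bromosuccinimide, O=C1CCC(=O)N1Br
Why: Electrophilic α-bromination of a silyl enol ether; bromine enters at the CH2 terminus because this gives the cation stabilised by both oxygen donors, and loss of silicon returns the vinylogous ester.

**Step 4**
Reactants: 4 (E)-4-(TBS-oxy)-2-methylbut-2-enoic acid; 6 (E)-1-bromo-4-methoxybut-3-en-2-one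
Product: 7 (E)-4-methoxy-2-oxobut-3-en-1-yl (E)-4-(TBS-oxy)-2-methylbut-2-enoate
Conditions: i-Pr2NEt, MeCN, 0 °C → rt
Reagents that add atoms: none
Why: SN2 O-alkylation of the carboxylate by the α-bromo ketone (phenacyl-type ester formation), which is much faster than conjugate attack on the vinylogous ester.

**Step 5**
Reactants: 7 (E)-4-methoxy-2-oxobut-3-en-1-yl (E)-4-(TBS-oxy)-2-methylbut-2-enoate
Product: 8 (E)-4-(dimethylamino)-2-oxobut-3-en-1-yl (E)-4-(TBS-oxy)-2-methylbut-2-enoate
Conditions: Me2NH (2 M in THF, 1.1 equiv), THF, −20 → 0 °C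
Reagents that add atoms: dimethylamine, CNC
Why: Addition–elimination (vinylogous transamidation) at the β-methoxy enone, which at low temperature is far faster than aminolysis of the ester, should give the E vinylogous amide.

**Step 6**
Reactants: 8 (E)-4-(dimethylamino)-2-oxobut-3-en-1-yl (E)-4-(TBS-oxy)-2-methylbut-2-enoate
Product: 9 (1Z,3E)-2-(TBS-oxy)-4-(dimethylamino)buta-1,3-dien-1-yl (E)-4-(TBS-oxy)-2-methylbut-2-enoate
Conditions: TBSOTf, Et3N, Et2O, −78 → 0 °C; used crude
Reagents that add atoms: tert-butyldimethylsilyl trifluoromethanesulfonate, CC(C)(C)[Si](C)(C)OS(=O)(=O)C(F)(F)F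
Why: Soft enolisation: O-silylation of the vinylogous amide gives a silyloxy iminium ion that is deprotonated at the acyloxymethyl carbon, which should give the diene with the two oxygens cis, as in the known 4-acyloxy-1-methoxy-3-silyloxybutadienes, without a strong base that could deprotonate the side-chain ester.

**Step 7**
Reactants: 10 2,2-diethoxy-1-(piperidin-1-yl)ethan-1-one; 11 isobutylmagnesium bromide (i-BuMgBr)
Product: 13 1,1-diethoxy-4-methylpentan-2-one, via bromomagnesium hemiaminal alkoxide 12 (not isolated)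
Conditions: THF, −78 → 0 °C; then H2O
Reagents that add atoms: none
Why: Acylation of a Grignard reagent by a tertiary α,α-dialkoxy amide, in which the chelated tetrahedral intermediate survives until work-up so that addition should stop at the ketone.

**Step 8**
Reactants: 13 1,1-diethoxy-4-methylpentan-2-one
Product: 15 (Z)-1,1-diethoxy-4-methylpent-2-en-2-yl propanoate, via potassium Z-enolate 14 (not isolated)
Conditions: KN(SiMe3)2, THF, −78 °C; then (EtCO)2O, −78 → 0 °C
Reagents that add atoms: propionic anhydride, CCC(=O)OC(=O)CC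
Why: Kinetic deprotonation on the CH2 side and O-acylation of the enolate by the anhydride; the bulky diethoxymethyl group should enforce the enolate with oxygen and isopropyl cis, the geometry that later becomes the cis C4/C5 relation.

**Step 9**
Reactants: 15 (Z)-1,1-diethoxy-4-methylpent-2-en-2-yl propanoate
Product: 16 (Z)-4-methyl-1-oxopent-2-en-2-yl propanoate [(Z)-2-(propionyloxy)-4-methylpent-2-enal]
Conditions: CF3CO2H/H2O, CHCl3, 0 °C
Reagents that add atoms: water, O
Why: Acid-catalysed acetal hydrolysis, much faster than cleavage of the enol ester; the Z isomer (isopropyl trans to CHO) is also the thermodynamically preferred one, so the geometry should hold.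

**Step 10**
Reactants: 9 (1Z,3E)-2-(TBS-oxy)-4-(dimethylamino)buta-1,3-dien-1-yl (E)-4-(TBS-oxy)-2-methylbut-2-enoate (1.5 equiv); 16 (Z)-4-methyl-1-oxopent-2-en-2-yl propanoate
Product: 18 (4S,5R,6R)-6-{[(E)-4-(TBS-oxy)-2-methylbut-2-enoyl]oxy}-4-formyl-5-isopropyl-4-(propionyloxy)cyclohex-2-en-1-one, via endo cycloadduct 17 (not isolated)
Conditions: (4R,5R)-2,2-dimethyl-α,α,α′,α′-tetra(1-naphthyl)-1,3-dioxolane-4,5-dimethanol (20 mol%), toluene, −60 → −20 °C; then 0.1 M HCl, THF/H2O, 0 °C
Reagents that add atoms: none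
Why: A concerted but asynchronous normal-demand [4+2] cycloaddition in which the amino and silyloxy donors make the acyloxy-bearing diene terminus the nucleophilic one, so that it bonds first to the β-carbon of the formyl-activated enal (C6–C5) and C3–C4 closes after it; the closest known reaction type is the hydrogen-bond (chiral diol) catalysed Diels–Alder reaction of 1-amino-3-silyloxybutadienes with α-substituted acroleins, which gives carbocycles and not hetero-Diels–Alder products. The single six-membered carbocycle is closed intermolecularly in the cycloaddition mode, suprafacial on both partners. C4 and C5: their relative configuration (propionate cis to isopropyl) is the Z geometry of 16 carried over, and their absolute configuration comes from the catalyst, whose hydrogen bond to the formyl oxygen should leave only the C2-Re/C3-Si face of the enal open. C6: trans to the isopropyl group through the formyl-endo transition state (the one that also keeps the isopropyl group exo) and the enol ether geometry of 9, and because C6 becomes α to the ketone any cis isomer can drain to this more stable trans arrangement, while the amino-bearing carbon stops being a stereocentre on elimination. The step needs regio-, chemo- (C=C over C=O), endo and facial selectivity; the first two rest on the donor pattern of 9 and the α-substitution of 16, the last on the catalyst. Dilute acid then hydrolyses the silyl enol ether and eliminates dimethylamine to unveil the enone while sparing the primary silyl ether.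

**Step 11**
Reactants: 18 (4S,5R,6R)-6-{[(E)-4-(TBS-oxy)-2-methylbut-2-enoyl]oxy}-4-formyl-5-isopropyl-4-(propionyloxy)cyclohex-2-en-1-one
Product: 19 (4S,5S,6R)-6-{[(E)-4-(TBS-oxy)-2-methylbut-2-enoyl]oxy}-5-isopropyl-4-(propionyloxy)cyclohex-2-en-1-one
Conditions: RhCl(PPh3)3 (1.1 equiv), PhCN, 110 °C
Reagents that add atoms: none
Why: Tsuji–Wilkinson decarbonylation: oxidative addition of the formyl C–H bond to monovalent rhodium, CO de-insertion and C–H reductive elimination proceed with retention, so H should take the place of CHO at C4 and the propionate stay cis to the isopropyl group.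

**Step 12**
Reactants: 19 (4S,5S,6R)-6-{[(E)-4-(TBS-oxy)-2-methylbut-2-enoyl]oxy}-5-isopropyl-4-(propionyloxy)cyclohex-2-en-1-one
Product: 20 (4S,5S,6R)-6-{[(E)-4-(TBS-oxy)-2-methylbut-2-enoyl]oxy}-2-(hydroxymethyl)-5-isopropyl-4-(propionyloxy)cyclohex-2-en-1-one
Conditions: HCHO (37% aq.), 4-(dimethylamino)pyridine (0.3 equiv), THF/H2O, rt
Reagents that add atoms: formaldehyde, C=O
Why: Morita–Baylis–Hillman hydroxymethylation (conjugate addition of the pyridine at C3, aldol reaction with formaldehyde at C2, elimination), a reaction type established for 4,6-dioxygenated cyclohex-2-enones; no stereocentre is formed and C6 is already in its stable trans arrangement.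

**Step 13**
Reactants: 20 (4S,5S,6R)-6-{[(E)-4-(TBS-oxy)-2-methylbut-2-enoyl]oxy}-2-(hydroxymethyl)-5-isopropyl-4-(propionyloxy)cyclohex-2-en-1-one
Product: 21 (4S,5S,6R)-6-{[(E)-4-hydroxy-2-methylbut-2-enoyl]oxy}-2-(hydroxymethyl)-5-isopropyl-4-(propionyloxy)cyclohex-2-en-1-one (target)
Conditions: HF·pyridine, THF/pyridine, 0 °C → rt
Reagents that add atoms: none
Why: Fluoride-mediated cleavage of the primary silyl ether under buffered, non-basic conditions that should leave both esters, the enone and the allylic alcohol untouched.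

**Compound list**
1 | (tert-butyldimethylsilyloxy)acetaldehyde | O=CCO[Si](C)(C)C(C)(C)C | starting material
2 | ethyl 2-(triphenylphosphoranylidene)propanoate | CCOC(=O)C(C)=P(c1ccccc1)(c1ccccc1)c1ccccc1 | starting material
3 | ethyl (E)-4-(TBS-oxy)-2-methylbut-2-enoate | CCOC(=O)/C(C)=C/CO[Si](C)(C)C(C)(C)C | intermediate
4 | (E)-4-(TBS-oxy)-2-methylbut-2-enoic acid | OC(=O)/C(C)=C/CO[Si](C)(C)C(C)(C)C | intermediate
5 | (E)-1-methoxy-3-(trimethylsilyloxy)buta-1,3-diene | CO/C=C/C(=C)O[Si](C)(C)C | starting material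
6 | (E)-1-bromo-4-methoxybut-3-en-2-one | CO/C=C/C(=O)CBr | intermediate
7 | (E)-4-methoxy-2-oxobut-3-en-1-yl (E)-4-(TBS-oxy)-2-methylbut-2-enoate | CO/C=C/C(=O)COC(=O)/C(C)=C/CO[Si](C)(C)C(C)(C)C | intermediate
8 | (E)-4-(dimethylamino)-2-oxobut-3-en-1-yl (E)-4-(TBS-oxy)-2-methylbut-2-enoate | CN(C)/C=C/C(=O)COC(=O)/C(C)=C/CO[Si](C)(C)C(C)(C)C | intermediate
9 | (1Z,3E)-2-(TBS-oxy)-4-(dimethylamino)buta-1,3-dien-1-yl (E)-4-(TBS-oxy)-2-methylbut-2-enoate | CN(C)/C=C/C(O[Si](C)(C)C(C)(C)C)=C/OC(=O)/C(C)=C/CO[Si](C)(C)C(C)(C)C | intermediate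
10 | 2,2-diethoxy-1-(piperidin-1-yl)ethan-1-one | CCOC(OCC)C(=O)N1CCCCC1 | starting material
11 | isobutylmagnesium bromide | CC(C)C[Mg]Br | starting material
12 | bromomagnesium 1,1-diethoxy-4-methyl-2-(piperidin-1-yl)pentan-2-olate | CCOC(OCC)C(CC(C)C)(O[Mg]Br)N1CCCCC1 | intermediate
13 | 1,1-diethoxy-4-methylpentan-2-one | CCOC(OCC)C(=O)CC(C)C | intermediate
14 | potassium (Z)-1,1-diethoxy-4-methylpent-2-en-2-olate | [K]O/C(=C\C(C)C)C(OCC)OCC | intermediate
15 | (Z)-1,1-diethoxy-4-methylpent-2-en-2-yl propanoate | CCC(=O)O/C(=C\C(C)C)C(OCC)OCC | intermediate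
16 | (Z)-4-methyl-1-oxopent-2-en-2-yl propanoate | CCC(=O)O/C(C=O)=C\C(C)C | intermediate
17 | endo cycloadduct: 2-(dimethylamino)-1-formyl-6-isopropyl-1-(propionyloxy)-4-(TBS-oxy)cyclohex-3-en-5-yl (E)-4-(TBS-oxy)-2-methylbut-2-enoate (formyl, dimethylamino and C5 acyloxy cis; propionyloxy and isopropyl on the other face) | CCC(=O)O[C@@]1(C=O)[C@H](N(C)C)C=C(O[Si](C)(C)C(C)(C)C)[C@H](OC(=O)/C(C)=C/CO[Si](C)(C)C(C)(C)C)[C@H]1C(C)C | intermediate
18 | (4S,5R,6R)-6-{[(E)-4-(TBS-oxy)-2-methylbut-2-enoyl]oxy}-4-formyl-5-isopropyl-4-(propionyloxy)cyclohex-2-en-1-one | CCC(=O)O[C@@]1(C=O)C=CC(=O)[C@H](OC(=O)/C(C)=C/CO[Si](C)(C)C(C)(C)C)[C@H]1C(C)C | intermediate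
19 | (4S,5S,6R)-6-{[(E)-4-(TBS-oxy)-2-methylbut-2-enoyl]oxy}-5-isopropyl-4-(propionyloxy)cyclohex-2-en-1-one | CCC(=O)O[C@H]1C=CC(=O)[C@H](OC(=O)/C(C)=C/CO[Si](C)(C)C(C)(C)C)[C@H]1C(C)C | intermediate
20 | (4S,5S,6R)-6-{[(E)-4-(TBS-oxy)-2-methylbut-2-enoyl]oxy}-2-(hydroxymethyl)-5-isopropyl-4-(propionyloxy)cyclohex-2-en-1-one | CCC(=O)O[C@H]1C=C(CO)C(=O)[C@H](OC(=O)/C(C)=C/CO[Si](C)(C)C(C)(C)C)[C@H]1C(C)C | intermediate
21 | (4S,5S,6R)-6-{[(E)-4-hydroxy-2-methylbut-2-enoyl]oxy}-2-(hydroxymethyl)-5-isopropyl-4-(propionyloxy)cyclohex-2-en-1-one | CCC(=O)O[C@H]1C=C(CO)C(=O)[C@H](OC(=O)/C(C)=C/CO)[C@H]1C(C)C | target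

**Step count**
Total: 13 steps. Longest linear sequence: 9 steps (1, 2, 4, 5, 6, 10, 11, 12, 13).

**Steps most likely to fail and fallbacks**

Step 10. The bond between the acyloxy-bearing diene terminus and the isopropyl-bearing enal carbon is hindered, so conversion may require temperatures at which hydrogen-bond catalysis discriminates the enal faces poorly, and an ester carbonyl may compete for the catalyst. The fallback moves stereocontrol from the catalyst to a covalently bound auxiliary on the diene. It sets out from 7: exchange with (2R,5R)-2,5-diphenylpyrrolidine in place of dimethylamine (MeCN, rt) should give (E)-4-[(2R,5R)-2,5-diphenylpyrrolidin-1-yl]-2-oxobut-3-en-1-yl (E)-4-(TBS-oxy)-2-methylbut-2-enoate F1. Silylation as in step 6 (TBSOTf, Et3N) should give the chiral diene (1Z,3E)-2-(TBS-oxy)-4-[(2R,5R)-2,5-diphenylpyrrolidin-1-yl]buta-1,3-dien-1-yl (E)-4-(TBS-oxy)-2-methylbut-2-enoate F2. Uncatalysed cycloaddition with 16 (toluene, rt → 40 °C) should then give the endo cycloadduct carrying the diphenylpyrrolidine F3, one phenyl group of the C2-symmetric amine blocking one diene face. Dilute HCl releases the recoverable amine and the route is rejoined at 18. The antipode of the amine is chosen on the same basis as that of the catalyst.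

Step 11. At the alkyl rhodium stage β-hydride elimination to the enol ester, allylic transposition or loss of the C4 configuration may compete with C–H reductive elimination, and the required temperature may degrade the γ-acyloxy enone. The fallback removes the one-carbon helper by a radical path. It sets out from 18: Pinnick oxidation (NaClO2, NaH2PO4, 2-methylbut-2-ene, t-BuOH/H2O) should give (1S,5R,6R)-5-{[(E)-4-(TBS-oxy)-2-methylbut-2-enoyl]oxy}-6-isopropyl-4-oxo-1-(propionyloxy)cyclohex-2-ene-1-carboxylic acid F4. Coupling with 1-hydroxypyridine-2(1H)-thione (N,N′-dicyclohexylcarbodiimide, CH2Cl2, dark) should give its 2-thioxopyridin-1(2H)-yl ester F5. Barton reductive decarboxylation (visible light, t-BuSH, benzene, rt) generates the stabilised radical at C4, which should take a hydrogen atom on the face opposite the neighbouring isopropyl group, and the route is rejoined at 19.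

Step 12. Conjugate addition of the amine catalyst next to the substituted C4 may be slow, and the two esters may suffer acyl cleavage or migration under the aqueous nucleophilic conditions. The fallback introduces the carbon by cross-coupling. It sets out from 19: α-iodination (I2, pyridine, CH2Cl2) should give (4R,5S,6R)-6-{[(E)-4-(TBS-oxy)-2-methylbut-2-enoyl]oxy}-2-iodo-5-isopropyl-4-(propionyloxy)cyclohex-2-en-1-one F6, and Stille coupling with (tributylstannyl)methanol (Pd(PPh3)4, dioxane, 80 °C) rejoins the route at 20.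

**Further compounds**
F1 | step 10 | (E)-4-[(2R,5R)-2,5-diphenylpyrrolidin-1-yl]-2-oxobut-3-en-1-yl (E)-4-(TBS-oxy)-2-methylbut-2-enoate | O=C(/C=C/N1[C@@H](c2ccccc2)CC[C@@H]1c1ccccc1)COC(=O)/C(C)=C/CO[Si](C)(C)C(C)(C)C
F2 | step 10 | (1Z,3E)-2-(TBS-oxy)-4-[(2R,5R)-2,5-diphenylpyrrolidin-1-yl]buta-1,3-dien-1-yl (E)-4-(TBS-oxy)-2-methylbut-2-enoate | CC(C)(C)[Si](C)(C)OC(/C=C/N1[C@@H](c2ccccc2)CC[C@@H]1c1ccccc1)=C\OC(=O)/C(C)=C/CO[Si](C)(C)C(C)(C)C
F3 | step 10 | endo cycloadduct as 17 with (2R,5R)-2,5-diphenylpyrrolidin-1-yl in place of dimethylamino | CCC(=O)O[C@@]1(C=O)[C@H](N2[C@@H](c3ccccc3)CC[C@@H]2c2ccccc2)C=C(O[Si](C)(C)C(C)(C)C)[C@H](OC(=O)/C(C)=C/CO[Si](C)(C)C(C)(C)C)[C@H]1C(C)C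
F4 | step 11 | (1S,5R,6R)-5-{[(E)-4-(TBS-oxy)-2-methylbut-2-enoyl]oxy}-6-isopropyl-4-oxo-1-(propionyloxy)cyclohex-2-ene-1-carboxylic acid | CCC(=O)O[C@@]1(C(=O)O)C=CC(=O)[C@H](OC(=O)/C(C)=C/CO[Si](C)(C)C(C)(C)C)[C@H]1C(C)C
F5 | step 11 | 2-thioxopyridin-1(2H)-yl (1S,5R,6R)-5-{[(E)-4-(TBS-oxy)-2-methylbut-2-enoyl]oxy}-6-isopropyl-4-oxo-1-(propionyloxy)cyclohex-2-ene-1-carboxylate | CCC(=O)O[C@@]1(C(=O)ON2C=CC=CC2=S)C=CC(=O)[C@H](OC(=O)/C(C)=C/CO[Si](C)(C)C(C)(C)C)[C@H]1C(C)C
F6 | step 12 | (4R,5S,6R)-6-{[(E)-4-(TBS-oxy)-2-methylbut-2-enoyl]oxy}-2-iodo-5-isopropyl-4-(propionyloxy)cyclohex-2-en-1-one | CCC(=O)O[C@H]1C=C(I)C(=O)[C@H](OC(=O)/C(C)=C/CO[Si](C)(C)C(C)(C)C)[C@H]1C(C)C
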